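**Plan**

- Retrosynthesis: after hydrolysis of two alkyl enol ethers, both ring bonds that tie the C(pentadecenyl)=C(OH) unit to the two quinone carbonyl carbons are cut at once. This leaves a four-carbon maleoyl unit O=C–C(CH3)=C(OMe)–C=O held on cobalt and a two-carbon ynol ether.
- Enabling feature: the all-sp2 six-membered quinone ring is a cis-enedione (its C(=O)–C(CH3)=C(O)–C(=O) carbons map onto the four-membered ring of squaric acid) plus one enol C=C at the oxidation level of an alkoxyalkyne. C–C oxidative addition turns the two carbonyl carbons, normally electrophiles, into cobalt-bound acyl groups, so one of them can bond to the oxygen-bearing alkyne carbon.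
- Further cuts: the C(sp)–CH2 bond of the ynol ether (alkylation of lithium ethoxyacetylide), the Z-olefin (Wittig) and the ring C–CH3 bond (MeLi on dimethyl squarate).
- Forward order: chain bromide, then ynol ether; four-membered dione, then five-membered cobaltacycle; the annulation builds the six-membered ring and joins the chain in the same step; hydrolysis ends the route.
- Stereochemistry: the Z double bond is the only stereo-element. It is set by a lithium-free Wittig reaction and is not touched afterwards.

Key step: step 6

Remark: the target is a 2,5-dihydroxy-1,4-benzoquinone whose tautomers interconvert rapidly; the route aims at the compound, drawn as the given tautomer.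

**Route**

Step 1
Reactants: 1 10-bromodecan-1-ol
Product: 2 10-bromodecanal
Conditions: TEMPO (cat.), PhI(OAc)2, CH2Cl2, rt
Reagents that add atoms: none
Why: TEMPO (oxoammonium) oxidation of a primary alcohol stops at the aldehyde and leaves the primary bromide untouched.

Step 2
Reactants: 2 10-bromodecanal; 3 pentyltriphenylphosphonium bromide
Product: 5 (Z)-1-bromopentadec-10-ene, via pentylidenetriphenylphosphorane 4 (not isolated)
Conditions: 3, NaN(SiMe3)2, THF, 0 °C; then 2, −78 °C to rt
Reagents that add atoms: none
Why: Wittig reaction of an unstabilised ylide made with a lithium-free base should pass through the kinetically favoured cis-oxaphosphetane and so give the Z-olefin, the aldehyde reacting at −78 °C much faster than the primary bromide.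

Step 3
Reactants: 5 (Z)-1-bromopentadec-10-ene; 6 ethoxyacetylene
Product: 8 (12Z)-1-ethoxyheptadec-12-en-1-yne, via lithium ethoxyacetylide 7 (not isolated)
Conditions: 6, n-BuLi, THF, −78 °C; then 5, HMPA, −78 °C to rt; chromatography on Et3N-deactivated silica
Reagents that add atoms: none
Why: SN2 alkylation of a lithium alkoxyacetylide with a primary bromide in THF/HMPA is an established way to 1-alkoxy-1-alkynes, and the basic work-up protects the acid-labile ynol ether.

Step 4
Reactants: 9 dimethyl squarate (3,4-dimethoxycyclobut-3-ene-1,2-dione)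
Product: 11 3-methoxy-4-methylcyclobut-3-ene-1,2-dione, via lithium alkoxide adduct 10 (not isolated)
Conditions: MeLi, THF, −78 °C; then 12 M HCl, CH2Cl2, rt
Reagents that add atoms: methyllithium, [Li]C; water, O
Why: 1,2-addition of the organolithium to one of the two equivalent squarate carbonyls, then acid-induced ionisation of the tertiary alcohol, capture of the methoxy-stabilised cyclobutenyl cation by water and loss of methanol (1,3-carbonyl transposition of a squarate adduct) should give the alkyl alkoxy cyclobutenedione.

Step 5
Reactants: 11 3-methoxy-4-methylcyclobut-3-ene-1,2-dione; 12 chlorotris(triphenylphosphine)cobalt, ClCo(PPh3)3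
Product: 14 chloro(dimethylglyoxime)(pyridine)(2-methoxy-3-methylmaleoyl)cobalt, ClCo(dmgH2)(py)[C(O)C(Me)=C(OMe)C(O)], via bis(triphenylphosphine) maleoylcobalt chloride 13 (not isolated)
Conditions: PhH, rt, N2; then dimethylglyoxime, pyridine, rt
Reagents that add atoms: dimethylglyoxime, CC(=NO)C(C)=NO; pyridine, c1ccncc1
Why: Oxidative addition of monovalent cobalt into the strained C(=O)–C(=O) bond of the cyclobutenedione (C–C bond activation) gives the cobaltacyclopentenedione of trivalent cobalt, and substitution of both phosphines by chelating dimethylglyoxime and pyridine should give the air-stable octahedral complex that reacts with alkynes without added Lewis acid.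

Step 6
Reactants: 14 chloro(dimethylglyoxime)(pyridine)(2-methoxy-3-methylmaleoyl)cobalt; 8 (12Z)-1-ethoxyheptadec-12-en-1-yne
Product: 15 2-ethoxy-5-methoxy-6-methyl-3-[(10Z)-pentadec-10-en-1-yl]cyclohexa-2,5-diene-1,4-dione
Conditions: 8 (1.1 equiv), ClCH2CH2Cl, 60 °C, N2, no Lewis acid; work-up in air
Reagents that add atoms: none
Why: Heating the 18-electron complex of trivalent cobalt frees a coordination site for the ynol ether; migratory insertion of the alkyne into one cobalt–acyl bond makes the first ring C–C bond and a seven-membered cobaltacycle, and C(acyl)–C(vinyl) reductive elimination makes the second and releases the quinone together with monovalent cobalt. The closest known reaction type is the benzoquinone annulation of alkynes with complexes of the type ClCo(dmgH2)(py)(maleoyl). The six-membered carbocycle is closed by that reductive elimination from the seven-membered metallacycle, overall a cobalt-templated [4+2] union of the four maleoyl carbons with the two alkyne carbons, and no stereocentre is created. The step needs regioselectivity (ring oxygens para) and chemoselectivity (alkyne over the remote Z-olefin, which does not insert). The orientation should be secured by matched polarisation of both partners: the acyl carbon next to C–CH3 is a vinylogous ester acyl (conjugated to OMe through the ring C=C) and hence the electron-rich, faster-migrating one, the acyl carbon next to C–OMe is the more electrophilic one, and in the cobalt-bound ynol ether the O-bearing carbon is the electrophilic and the alkyl-bearing carbon the nucleophilic terminus, so the electron-rich acyl joins the O-bearing carbon and the alkyl-bearing carbon joins the electrophilic acyl, which puts each alkoxy group in conjugation with its own carbonyl. Lewis acids are left out because they would bind the more basic vinylogous ester oxygen and could reverse this bias, and because they would destroy the ynol ether.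

Step 7
Reactants: 15 2-ethoxy-5-methoxy-6-methyl-3-[(10Z)-pentadec-10-en-1-yl]cyclohexa-2,5-diene-1,4-dione
Product: 17 2,5-dihydroxy-3-methyl-6-[(10Z)-pentadec-10-en-1-yl]cyclohexa-2,5-diene-1,4-dione, via disodium quinonediolate 16 (not isolated)
Conditions: 2 M NaOH, EtOH, 60 °C; then 1 M HCl, 0 °C
Reagents that add atoms: NaOH (sodium hydroxide), [Na+].[OH-]
Why: Hydroxide adds to the two alkoxy-bearing ring carbons and expels methoxide and ethoxide (addition–elimination, saponification of vinylogous esters), acidification protonates the dianion, and the isolated Z-olefin is inert to these conditions.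

**Compound list**

1 | 10-bromodecan-1-ol | OCCCCCCCCCCBr | starting material
2 | 10-bromodecanal | O=CCCCCCCCCCBr | intermediate
3 | pentyltriphenylphosphonium bromide | CCCCC[P+](c1ccccc1)(c1ccccc1)c1ccccc1.[Br-] | starting material
4 | pentylidenetriphenylphosphorane (ylide) | CCCCC=P(c1ccccc1)(c1ccccc1)c1ccccc1 | intermediate
5 | (Z)-1-bromopentadec-10-ene | CCCC/C=C\CCCCCCCCCBr | intermediate
6 | ethoxyacetylene (ethoxyethyne) | CCOC#C | starting material
7 | lithium ethoxyacetylide | CCOC#C[Li] | intermediate
8 | (12Z)-1-ethoxyheptadec-12-en-1-yne | CCCC/C=C\CCCCCCCCCC#COCC | intermediate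
9 | dimethyl squarate (3,4-dimethoxycyclobut-3-ene-1,2-dione) | COC1=C(OC)C(=O)C1=O | starting material
10 | lithium 2,3-dimethoxy-1-methyl-4-oxocyclobut-2-en-1-olate (1,2-adduct of MeLi) | COC1=C(OC)C(C)(O[Li])C1=O | intermediate
11 | 3-methoxy-4-methylcyclobut-3-ene-1,2-dione | COC1=C(C)C(=O)C1=O | intermediate
12 | chlorotris(triphenylphosphine)cobalt, ClCo(PPh3)3 (monovalent cobalt; donor bonds drawn charge-separated) | Cl[Co-3]([P+](c1ccccc1)(c1ccccc1)c1ccccc1)([P+](c1ccccc1)(c1ccccc1)c1ccccc1)[P+](c1ccccc1)(c1ccccc1)c1ccccc1 | starting material
13 | chloro(2-methoxy-3-methylmaleoyl)bis(triphenylphosphine)cobalt, ClCo(PPh3)2[C(O)C(Me)=C(OMe)C(O)] (trivalent cobalt; five-membered cobaltacyclopentenedione) | O=C1C(C)=C(OC)C(=O)[Co-2]1(Cl)([P+](c2ccccc2)(c2ccccc2)c2ccccc2)[P+](c2ccccc2)(c2ccccc2)c2ccccc2 | intermediate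
14 | chloro(dimethylglyoxime)(pyridine)(2-methoxy-3-methylmaleoyl)cobalt, ClCo(dmgH2)(py)[C(O)C(Me)=C(OMe)C(O)] (trivalent cobalt; neutral N,N-chelating dimethylglyoxime) | O=C1C(C)=C(OC)C(=O)[Co-3]12(Cl)([n+]3ccccc3)[N+](O)=C(C)C(C)=[N+]2O | intermediate
15 | 2-ethoxy-5-methoxy-6-methyl-3-[(10Z)-pentadec-10-en-1-yl]cyclohexa-2,5-diene-1,4-dione | CCCC/C=C\CCCCCCCCCC1=C(OCC)C(=O)C(C)=C(OC)C1=O | intermediate
16 | disodium 2-methyl-3,6-dioxo-5-[(10Z)-pentadec-10-en-1-yl]cyclohexa-1,4-diene-1,4-diolate | CCCC/C=C\CCCCCCCCCC1=C([O-])C(=O)C(C)=C([O-])C1=O.[Na+].[Na+] | intermediate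
17 | 2,5-dihydroxy-3-methyl-6-[(10Z)-pentadec-10-en-1-yl]cyclohexa-2,5-diene-1,4-dione | CCCC/C=C\CCCCCCCCCC1=C(O)C(=O)C(C)=C(O)C1=O | target

**Count**

Total steps: 7. Longest linear sequence: 5 steps (steps 1, 2, 3, 6, 7); the cobalt branch (steps 4, 5) joins at step 6.

**Steps most likely to fail**

1. Step 6. The ynol ether may insert in the reverse orientation, so that the ring oxygens end meta, or it may decompose (loss of ethylene to a ketene, hydration) before it inserts. The fallback sets out from 5 and comes back at 17. Commercial 1,2,4,5-tetramethoxybenzene is lithiated (n-BuLi, THF, 0 °C) and methylated (MeI) to 1,2,4,5-tetramethoxy-3-methylbenzene F1. A second ortho-lithiation at the one remaining ring position and alkylation with bromide 5 (THF/HMPA) should give 1,2,4,5-tetramethoxy-3-methyl-6-[(10Z)-pentadec-10-en-1-yl]benzene F2. Oxidative demethylation with (NH4)2Ce(NO3)6 (MeCN/H2O, 0 °C) should give 2,5-dimethoxy-3-methyl-6-[(10Z)-pentadec-10-en-1-yl]cyclohexa-2,5-diene-1,4-dione F3, which is hydrolysed under the conditions of step 7 to 17. Here the substitution pattern is fixed by the arene, so no question of orientation arises.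

2. Step 3. The weakly nucleophilic alkoxyacetylide may displace the bromide slowly, with competing elimination, and the ynol ether may be hydrolysed during isolation. The fallback sets out from 5 and comes back at 17. Displacement of the bromide of 5 with LiC≡CH·H2NCH2CH2NH2 in DMSO gives (12Z)-heptadec-12-en-1-yne F4. Deprotonation (n-BuLi, THF, −78 °C), oxidation of the lithium acetylide to the lithium ynolate with LiOO-t-Bu (from t-BuOOH and LiN(SiMe3)2) and O-silylation with i-Pr3SiOTf should give {[(12Z)-heptadec-12-en-1-yn-1-yl]oxy}tri(propan-2-yl)silane F5, a robust siloxyalkyne. F5 takes the place of 8 in step 6, with the same polarity argument, and should give 2-methoxy-3-methyl-6-[(10Z)-pentadec-10-en-1-yl]-5-{[tri(propan-2-yl)silyl]oxy}cyclohexa-2,5-diene-1,4-dione F6. Under the conditions of step 7, hydroxide cleaves the silyl enol ether and the methyl enol ether to give 17.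

3. Step 2. Z-selectivity may erode through equilibration of the Wittig intermediates, leaving an E-isomer that cannot be separated later. The fallback sets out from 2 and comes back at 5. Ohira–Bestmann homologation of 2 (dimethyl (1-diazo-2-oxopropyl)phosphonate, K2CO3, MeOH, rt) gives 11-bromoundec-1-yne F7. Its lithium acetylide (n-BuLi, THF, −78 °C) is alkylated with butyl trifluoromethanesulfonate in THF without a dipolar cosolvent, where the primary bromide does not compete, to give 15-bromopentadec-5-yne F8. Semihydrogenation (H2, Pd/CaCO3 poisoned with Pb(OAc)2, quinoline, hexane) adds hydrogen syn on the catalyst surface and should give 5 with the Z geometry.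

**Further compounds**

F1 | step 6 | 1,2,4,5-tetramethoxy-3-methylbenzene | COc1cc(OC)c(OC)c(C)c1OC
F2 | step 6 | 1,2,4,5-tetramethoxy-3-methyl-6-[(10Z)-pentadec-10-en-1-yl]benzene | CCCC/C=C\CCCCCCCCCc1c(OC)c(OC)c(C)c(OC)c1OC
F3 | step 6 | 2,5-dimethoxy-3-methyl-6-[(10Z)-pentadec-10-en-1-yl]cyclohexa-2,5-diene-1,4-dione | CCCC/C=C\CCCCCCCCCC1=C(OC)C(=O)C(C)=C(OC)C1=O
F4 | step 3 | (12Z)-heptadec-12-en-1-yne | CCCC/C=C\CCCCCCCCCC#C
F5 | step 3 | {[(12Z)-heptadec-12-en-1-yn-1-yl]oxy}tri(propan-2-yl)silane | CCCC/C=C\CCCCCCCCCC#CO[Si](C(C)C)(C(C)C)C(C)C
F6 | step 3 | 2-methoxy-3-methyl-6-[(10Z)-pentadec-10-en-1-yl]-5-{[tri(propan-2-yl)silyl]oxy}cyclohexa-2,5-diene-1,4-dione | CCCC/C=C\CCCCCCCCCC1=C(O[Si](C(C)C)(C(C)C)C(C)C)C(=O)C(C)=C(OC)C1=O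
F7 | step 2 | 11-bromoundec-1-yne | C#CCCCCCCCCCBr
F8 | step 2 | 15-bromopentadec-5-yne | CCCCC#CCCCCCCCCCBr
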